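All runs were generated by integration for an exercise; the scatter is artificial.

The closed, stirred vessel holds the racemate of E and J with single-handed Z at fixed volume and temperature, and the question is how far the excess of D over G has sunk when the flask stops.

| setting | blue | grey | teal | flask |
|---|---|---|---|---|
| E | 0.028 M | 0.044 M | 0.020 M | 0.020 M |
| J | 0.028 M | 0.044 M | 0.020 M | 0.020 M |
| Z | 0.080 M | 0.080 M | 0.12 M | 0.0800 M |
| remark | run made earlier | run made earlier | run made earlier |  |
| time |  |  |  | 50 min |

| run | time / min | D / % | G / % |
|---|---|---|---|
| blue | 2.50 | 53.5 | 7.7 |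
| blue | 5.00 | 58.4 | 9.9 |
| blue | 8.00 | 62.7 | 10.8 |
| blue | 15.0 | 67.8 | 14.5 |
| blue | 30.0 | 70.6 | 12.9 |
| grey | 2.50 | 49.6 | 6.3 |
| grey | 5.00 | 55.3 | 8.8 |
| grey | 8.00 | 59.3 | 6.6 |
| grey | 15.0 | 63.4 | 7.8 |
| grey | 30.0 | 63.8 | 8.7 |
| teal | 2.50 | 55.2 | 11.6 |
| teal | 8.00 | 63.5 | 21.5 |
| teal | 15.0 | 66.9 | 22.8 |
| teal | 20.0 | 68.9 | 25.1 |
| teal | 30.0 | 69.8 | 24.6 |

(scatter of a reading: 1 percentage point)

- Z is single-handed; E and J are mirror images of each other, charged as a racemate, each of them at the stated concentration
- what has gone into L counts as reacted
- an excess is the difference of the two amounts in percent of their sum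
- an excess is below zero if the other one leads
- the handed part of Z does not stay in what it makes, so the products of the two hands are mirror images too

- excess of D over G in the product at 2.5 min
- excess of D over G in the product at 50 min
- part of the E and J charged together that has reacted at 50 min

I bracket the end excess. Between 15.0 min and 30.0 min grey D reads 63.4% and then 63.8%, but blue D reads 67.8% and then 70.6%, and teal D 66.9% and then 69.8%, so the last readings at 30.0 min are the latest values I have, not proven end values, and my bracket is an estimate.

I count Z in equivalents on E and J together. The blue run has 1.43 equivalents and its last reading gives an excess of 69.1%. The teal run has 3.00 and its last reading gives 47.9%. The flask has 2.00, more than blue and less than teal , so blue is my ceiling and teal my floor.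

To tighten this, I draw a straight line between them and read the equivalent cost, the points of end excess lost per equivalent of Z: 14 percentage points. The grey run, left out of the line, has 0.909 equivalents; the line gives 76.1% there, and its readings give 76.0%. For the flask I commit to 61.4%.

The forecast, reasoning that “The partition therefore depends on Z”, gives 73% early, 66% at the end and 90% reacted. Its end excess lies inside my bracket, 4.6 points above my figure.

The flask gives 75.4% early, 64.2% at the end and 89.6% reacted.

    Z + E → D (k = 40.3 M⁻¹ min⁻¹)
    Z + J → G (k = 1.30 M⁻¹ min⁻¹)
    E ⇌ L (K = 0.0120, k = 0.121 min⁻¹)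
    J ⇌ L (K = 0.0120, k = 0.121 min⁻¹)
    Z → Q (k = 7.47 × 10⁻⁴ min⁻¹)
    Z → X (k = 0.106 min⁻¹)

At 50.0 min Z, the limiting reagent, stands at 0.0192% of its charge, with X at 0.0439 M. The equivalent cost carries to a neighbouring flask with 0.14 M of Z, which is 3.50 equivalents: counted down from blue, it gives 41.1%, and that flask ends at 44.4%.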